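**Retrosynthetic overview**
- Target ⇐ O-demethylation of 2-methoxy-6-(10-phenyldecyl)benzoic acid.
- That acid ⇐ aryl C6–CH2 bond made by a carboxylate-directed, anti-Markovnikov C–H hydroarylation of 10-phenyldec-1-ene with 2-methoxybenzoic acid (the proposed new step).
- 10-Phenyldec-1-ene ⇐ Ph–CH2 bond made by Cu-catalysed coupling of phenylmagnesium bromide with 10-bromodec-1-ene.
- No ring is formed: both benzene rings are bought, and the only ring-related event is the C–H alkylation at C6 of the salicylate ring.

Assumption: the target, 2-hydroxy-6-(10-phenyldecyl)benzoic acid, has no stereocentre and no stereogenic double bond, so it is achiral and "single enantiomer" requires no stereocontrol.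

**Route**

Step 1
Reactants: 1 10-bromodec-1-ene; 2 phenylmagnesium bromide (1.0 M in THF, 1.3 equiv)
Product: 3 10-phenyldec-1-ene
Conditions: Li2CuCl4 (3 mol%), NMP (4 equiv), THF, 0 °C → rt, 3 h; aq NH4Cl
Reagents that add atoms: none
Why: Kochi-type Cu-catalysed cross-coupling of a Grignard reagent with a primary alkyl bromide, which leaves the remote terminal alkene untouched and creates no stereocentre.

Step 2
Reactants: 4 2-methoxybenzoic acid (1.0 equiv); 3 10-phenyldec-1-ene (1.5 equiv)
Product: 5 2-methoxy-6-(10-phenyldecyl)benzoic acid
Conditions: [Ru(O2CMes)2(p-cymene)] (5 mol%), PhMe (0.5 M), 100 °C, 24 h, Ar; then 1 M HCl, acid–base extraction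
Reagents that add atoms: none
Why: Proposed new method: carboxylic-acid-directed, anti-Markovnikov hydroarylation of an unactivated α-olefin, an addition with no co-product — the mesitoate ligands on Ru(II) exchange with 4, carboxylate-assisted C–H ruthenation (concerted metalation–deprotonation) occurs at C6, the only C–H ortho to CO2H because C2 carries OMe, giving a five-membered ruthenacycle; the terminal alkene of 3 inserts into Ru–aryl with the aryl going to the unhindered CH2 terminus, and the alkyl–Ru bond is then protonated by the free acid (4 or 5, always one full equivalent present), so protodemetalation should outrun β-hydride loss, and any Ru chain-walking before protonation still gives the same saturated chain; 5 has no second ortho C–H and cannot over-alkylate; the closest known reaction types are the Ru(II)/carboxylate-assisted linear hydroarylation of unactivated alkenes directed by N-heteroaryl groups and the Ru(II) carboxylate-directed ortho-C–H hydroarylation of alkynes by benzoic acids; no stereocentre is formed.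

Step 3
Reactants: 5 2-methoxy-6-(10-phenyldecyl)benzoic acid
Product: 7 2-hydroxy-6-(10-phenyldecyl)benzoic acid, via cyclic bromoboron salicylate 6 (not isolated)
Conditions: BBr3 (3 equiv), CH2Cl2, −78 °C → rt, 4 h; then H2O, 0 °C
Reagents that add atoms: boron tribromide, BrB(Br)Br (its B and one Br are held in intermediate 6 only; none of its atoms remains in 7)
Why: Lewis-acid aryl methyl ether cleavage, in which BBr3 binds the methoxy oxygen with chelation help from the neighbouring carboxyl group, bromide removes the methyl group by SN2, and water hydrolyses the B–O bonds of 6 to release 7, while the alkyl chain and both arenes are inert and there is no stereocentre to set or lose.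

**Compound list**
1 | 10-bromodec-1-ene | C=CCCCCCCCCBr | starting material
2 | phenylmagnesium bromide | Br[Mg]c1ccccc1 | starting material
3 | 10-phenyldec-1-ene | C=CCCCCCCCCc1ccccc1 | intermediate
4 | 2-methoxybenzoic acid | COc1ccccc1C(=O)O | starting material
5 | 2-methoxy-6-(10-phenyldecyl)benzoic acid | COc1cccc(CCCCCCCCCCc2ccccc2)c1C(=O)O | intermediate
6 | 2-bromo-5-(10-phenyldecyl)-4H-1,3,2-benzodioxaborinin-4-one (cyclic bromoboron salicylate, not isolated) | O=C1OB(Br)Oc2cccc(CCCCCCCCCCc3ccccc3)c21 | intermediate
7 | 2-hydroxy-6-(10-phenyldecyl)benzoic acid | O=C(O)c1c(O)cccc1CCCCCCCCCCc1ccccc1 | target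

**Totals**
Total step count: 3. Longest linear sequence: 3 steps (1 → 3 → 5 → 7).

**Three steps most likely to fail, with fallbacks**

1. Step 2 (the proposed new hydroarylation). The risks are weak carboxylate direction, Ru–H isomerisation of 3 to unreactive internal alkenes, ortho-alkenylation by β-hydride loss, and protodecarboxylation of the 2,6-disubstituted acid. The fallback uses known chemistry only, sets out from 4 (and uses 3), and comes back at 5. Compound 4 is deprotonated twice with s-BuLi/TMEDA (2.2 equiv, THF, −78 °C); the carboxylate directs the ring lithiation to C6, giving lithium 2-lithio-6-methoxybenzoate F3 (not isolated). Quenching with I2 gives 2-iodo-6-methoxybenzoic acid F4, and MeI/K2CO3 in DMF converts it into methyl 2-iodo-6-methoxybenzoate F5. Separately, 3 is hydroborated at the terminal carbon with 9-BBN-H (THF, 0 °C → rt) to 9-(10-phenyldecyl)-9-borabicyclo[3.3.1]nonane F6. F6 is joined to F5 in a B-alkyl Suzuki–Miyaura coupling (PdCl2(dppf) 3 mol%, aq K3PO4, THF/DMF, 60 °C) to give methyl 2-methoxy-6-(10-phenyldecyl)benzoate F7. Saponification of the hindered ester (KOH, DMSO/H2O, 100 °C; then HCl) returns 5, and step 3 follows unchanged.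

2. Step 1 (Cu-catalysed aryl Grignard alkylation). The risks are biphenyl from homocoupling, sluggish aryl transfer, and elimination of the bromide. The fallback reverses the polarity of the partners, sets out from 1 and comes back at 3. Compound 1 is converted with Mg turnings (THF, 40 °C) into dec-9-en-1-ylmagnesium bromide F2, which is coupled with purchased bromobenzene F1 in a Pd-catalysed Kumada–Corriu sp3–sp2 coupling (PdCl2(dppf) 1 mol%, THF, rt → 50 °C) to give 3.

3. Step 3 (BBr3 demethylation). The risks are incomplete cleavage, acid-promoted decarboxylation of the electron-rich 2,6-disubstituted salicylic acid, and troublesome boron removal. The fallback changes the protecting-group strategy so that the last step is a neutral hydrogenolysis; it sets out from 3 and comes back at 7. It is only needed once step 2 has already delivered 5, so it reuses the then-validated hydroarylation. Purchased 2-(benzyloxy)benzoic acid F8 is alkylated with 3 under the step 2 conditions to give 2-(benzyloxy)-6-(10-phenyldecyl)benzoic acid F9. Hydrogenolysis (H2 1 atm, 10% Pd/C, EtOAc, rt) removes the benzyl group and gives 7; it would also saturate any ortho-alkenyl by-product to the same chain.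

**Further compounds**
F1 | step 1 | bromobenzene (purchased input) | Brc1ccccc1
F2 | step 1 | dec-9-en-1-ylmagnesium bromide | C=CCCCCCCCC[Mg]Br
F3 | step 2 | lithium 2-lithio-6-methoxybenzoate | [Li]c1cccc(OC)c1C(=O)O[Li]
F4 | step 2 | 2-iodo-6-methoxybenzoic acid | COc1cccc(I)c1C(=O)O
F5 | step 2 | methyl 2-iodo-6-methoxybenzoate | COC(=O)c1c(I)cccc1OC
F6 | step 2 | 9-(10-phenyldecyl)-9-borabicyclo[3.3.1]nonane | c1ccccc1CCCCCCCCCCB1C2CCCC1CCC2
F7 | step 2 | methyl 2-methoxy-6-(10-phenyldecyl)benzoate | COC(=O)c1c(CCCCCCCCCCc2ccccc2)cccc1OC
F8 | step 3 | 2-(benzyloxy)benzoic acid (purchased input) | O=C(O)c1ccccc1OCc1ccccc1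
F9 | step 3 | 2-(benzyloxy)-6-(10-phenyldecyl)benzoic acid | O=C(O)c1c(OCc2ccccc2)cccc1CCCCCCCCCCc1ccccc1
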